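## Retrosynthetic overview

- The target comes from its 4,5‑acetonide by hydrolysis; the trans‑oxirane is installed last, on the 10‑membered (6E)‑alkene lactone, by epoxidation directed by the C8 hydroxyl.
- The 10‑membered lactone is closed by a homologative photo‑Wolff macrolactonisation of an open‑chain α‑diazoketone, which forms C3–C4 and O1–C2 in one step.
- The diazoketone comes from an acid made by photochemical iridium/nickel decarboxylative vinylation (C5–C6 bond) of D‑tartaric acid acetonide diacid with an (E)‑vinyl iodide.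
- The vinyl iodide comes from a D‑xylose‑derived furanose: butyl coupling at C5, C3 inversion by oxidation/reduction, O3 acylation, acetonide hydrolysis, Takai olefination.
- The side‑chain acid comes from the (R)‑Roche ester. Ring order: furanose and dioxolane are bought, the furanose is opened, then the 10‑membered lactone and finally the oxirane are formed.

Assumption: positions are numbered as in the lactone (O1, C2 carbonyl … C10 bearing pentyl) also for open‑chain precursors; the Roche ester, the D‑tartrate acetonide diester and the xylose tosylate are bought, and the lactol of step 10 is used as its anomeric mixture.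

## Route

Step 1
Reactants: 1 methyl (R)-3-hydroxy-2-methylpropanoate
Product: 2 methyl (R)-2-methyl-3-(tosyloxy)propanoate
Conditions: TsCl, pyridine, CH2Cl2, 0 °C
Reagents that add atoms: p-toluenesulfonyl chloride, Cc1ccc(cc1)S(Cl)(=O)=O
Why: Tosylation of the primary alcohol; the stereocentre is not touched.

Step 2
Reactants: 2 methyl (R)-2-methyl-3-(tosyloxy)propanoate
Product: 3 methyl (R)-2-methylbutanoate
Conditions: Me2CuLi (from MeLi, CuI), Et2O, −30 → 0 °C
Reagents that add atoms: lithium dimethylcuprate, [Li+].C[Cu-]C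
Why: Gilman cuprate SN2 displacement of the primary tosylate outpaces attack on the ester at low temperature, and the neighbouring stereocentre is not involved.

Step 3
Reactants: 3 methyl (R)-2-methylbutanoate
Product: 5 ethyl (2E,4R)-2,4-dimethylhex-2-enoate, via (R)-2-methylbutanal 4 (not isolated)
Conditions: i-Bu2AlH, CH2Cl2, −78 °C; then Ph3P=C(Me)CO2Et, −78 °C → rt
Reagents that add atoms: ethyl 2-(triphenylphosphoranylidene)propanoate, CCOC(=O)C(C)=P(c1ccccc1)(c1ccccc1)c1ccccc1
Why: Partial ester reduction followed in the same pot by Wittig olefination with an α-methyl stabilised ylide gives the (E)-trisubstituted enoate and traps the α-chiral aldehyde before it can epimerise.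

Step 4
Reactants: 5 ethyl (2E,4R)-2,4-dimethylhex-2-enoate
Product: 6 (2E,4R)-2,4-dimethylhex-2-enoic acid
Conditions: LiOH, THF/MeOH/H2O, 40 °C; then 1 M HCl
Reagents that add atoms: lithium hydroxide, [Li+].[OH-]
Why: Ester saponification; the γ-stereocentre is not acidic enough to be disturbed.

Step 5
Reactants: 7 dimethyl (4S,5S)-2,2-dimethyl-1,3-dioxolane-4,5-dicarboxylate (dimethyl 2,3-O-isopropylidene-D-tartrate)
Product: 8 (4S,5S)-2,2-dimethyl-1,3-dioxolane-4,5-dicarboxylic acid
Conditions: KOH (2.2 equiv), MeOH/H2O, 0 °C → rt; then 1 M HCl to pH 2, 0 °C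
Reagents that add atoms: potassium hydroxide, [K+].[OH-]
Why: Double saponification; the electron-poor trans-dioxolane survives brief cold acidification and trans is also the thermodynamic arrangement.

Step 6
Reactants: 9 1,2-O-isopropylidene-5-O-tosyl-α-D-xylofuranose
Product: 10 5-C-butyl-5-deoxy-1,2-O-isopropylidene-α-D-xylofuranose
Conditions: n-BuMgBr (3 equiv), Li2CuCl4 (5 mol %), THF, −30 → 0 °C
Reagents that add atoms: butylmagnesium bromide, CCCC[Mg]Br
Why: Copper-catalysed Grignard coupling (Kochi–Schlosser alkylation) at the primary tosylate builds the pentyl chain; any 3,5-anhydro oxetane formed from the alkoxide is opened at C5 by the same reagent, and no stereocentre is touched.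

Step 7
Reactants: 10 5-C-butyl-5-deoxy-1,2-O-isopropylidene-α-D-xylofuranose
Product: 11 5-C-butyl-5-deoxy-1,2-O-isopropylidene-α-D-erythro-pentofuranos-3-ulose
Conditions: Dess–Martin periodinane, CH2Cl2, rt
Reagents that add atoms: none
Why: Dess–Martin oxidation of the only free (secondary) alcohol.

Step 8
Reactants: 11 5-C-butyl-5-deoxy-1,2-O-isopropylidene-α-D-erythro-pentofuranos-3-ulose
Product: 12 5-C-butyl-5-deoxy-1,2-O-isopropylidene-α-D-ribofuranose
Conditions: NaBH4, EtOH/H2O (4:1), 0 °C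
Reagents that add atoms: none
Why: Borohydride reduction from the convex β-face of the cis-fused bicycle, away from the 1,2-acetonide, gives the ribo alcohol (future C9) under substrate control.

Step 9
Reactants: 12 5-C-butyl-5-deoxy-1,2-O-isopropylidene-α-D-ribofuranose; 6 (2E,4R)-2,4-dimethylhex-2-enoic acid
Product: 14 5-C-butyl-5-deoxy-3-O-[(2E,4R)-2,4-dimethylhex-2-enoyl]-1,2-O-isopropylidene-α-D-ribofuranose, via mixed anhydride 13 (not isolated)
Conditions: 2,4,6-Cl3C6H2COCl, Et3N, THF, rt; then 12, DMAP, PhMe, rt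
Reagents that add atoms: none
Why: Yamaguchi esterification of the only free hydroxyl (O3, the future C9 oxygen), so the acyl group is placed unambiguously between the future C8 and C10 oxygens.

Step 10
Reactants: 14 5-C-butyl-5-deoxy-3-O-[(2E,4R)-2,4-dimethylhex-2-enoyl]-1,2-O-isopropylidene-α-D-ribofuranose
Product: 15 5-C-butyl-5-deoxy-3-O-[(2E,4R)-2,4-dimethylhex-2-enoyl]-D-ribofuranose (anomeric mixture)
Conditions: CF3CO2H/H2O (4:1), 0 °C → rt
Reagents that add atoms: water, O
Why: Acid-catalysed hydrolysis of the anomeric acetonide frees the lactol; the hindered secondary enoate is stable to aqueous acid and migrates only slowly without base.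

Step 11
Reactants: 15 5-C-butyl-5-deoxy-3-O-[(2E,4R)-2,4-dimethylhex-2-enoyl]-D-ribofuranose
Product: 16 (1E,3S,4R,5R)-3,5-dihydroxy-1-iododec-1-en-4-yl (2E,4R)-2,4-dimethylhex-2-enoate
Conditions: CrCl2 (8 equiv), CHI3 (3 equiv), THF/1,4-dioxane (1:6), 0 °C → rt
Reagents that add atoms: iodoform, IC(I)I
Why: Takai iodo-olefination of the open-chain aldehyde in equilibrium with the lactol gives the (E)-vinyl iodide (C6) under non-basic conditions that tolerate the ester and free hydroxyls, and frees O4 as the C10 hydroxyl.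

Step 12
Reactants: 16 (1E,3S,4R,5R)-3,5-dihydroxy-1-iododec-1-en-4-yl (2E,4R)-2,4-dimethylhex-2-enoate; 8 (4S,5S)-2,2-dimethyl-1,3-dioxolane-4,5-dicarboxylic acid
Product: 17 (4S,5R)-5-[(1E,3S,4R,5R)-4-{[(2E,4R)-2,4-dimethylhex-2-enoyl]oxy}-3,5-dihydroxydec-1-en-1-yl]-2,2-dimethyl-1,3-dioxolane-4-carboxylic acid
Conditions: 8 (3 equiv), [Ir{dF(CF3)ppy}2(dtbbpy)]PF6 (1 mol %), NiCl2·glyme (5 mol %), dtbbpy (5 mol %), Cs2CO3 (1.5 equiv), DMSO, 450 nm LEDs, 25 °C
Reagents that add atoms: none
Why: Metallaphotoredox decarboxylative C(sp3)–C(sp2) coupling. The α-oxy radical from one carboxylate of the C2-symmetric diacid (used in excess as its buffered mono-caesium salt) is captured by the vinylnickel species and couples trans to the neighbouring dioxolane substituent, which sets C5 under substrate control and keeps the (E)-geometry.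

Step 13
Reactants: 17 (4S,5R)-5-[(1E,3S,4R,5R)-4-{[(2E,4R)-2,4-dimethylhex-2-enoyl]oxy}-3,5-dihydroxydec-1-en-1-yl]-2,2-dimethyl-1,3-dioxolane-4-carboxylic acid
Product: 19 (1E,3S,4R,5R)-1-[(4R,5S)-5-(diazoacetyl)-2,2-dimethyl-1,3-dioxolan-4-yl]-3,5-dihydroxydec-1-en-4-yl (2E,4R)-2,4-dimethylhex-2-enoate, via isobutyl carbonic anhydride 18 (not isolated)
Conditions: i-BuOCOCl, N-methylmorpholine, THF, −20 °C; then CH2N2, Et2O, 0 °C
Reagents that add atoms: diazomethane, C=[N+]=[N-]
Why: Mixed-anhydride acylation of diazomethane (first half of an Arndt–Eistert homologation) is faster than any reaction of the free secondary hydroxyls, and the trans-dioxolane cannot epimerise to a more stable form.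

Step 14
Reactants: 19 (1E,3S,4R,5R)-1-[(4R,5S)-5-(diazoacetyl)-2,2-dimethyl-1,3-dioxolan-4-yl]-3,5-dihydroxydec-1-en-4-yl (2E,4R)-2,4-dimethylhex-2-enoate
Product: 21 (4R,5R,6E,8S,9S,10R)-8-hydroxy-4,5-(isopropylidenedioxy)-2-oxo-10-pentyl-3,4,5,8,9,10-hexahydro-2H-oxecin-9-yl (2E,4R)-2,4-dimethylhex-2-enoate, via ketene 20 (not isolated)
Conditions: hν (365 nm LED), PhMe (0.5 mM, slow addition), 4 Å MS, 25 °C
Reagents that add atoms: none
Why: Proposed new method: homologative photo-Wolff macrolactonisation. Excitation of the s-cis α-diazoketone expels N2 with concerted 1,2-shift of C4 (retention, as in every Wolff rearrangement) to a monoalkylketene; at 0.5 mM in a non-nucleophilic solvent this can be captured only by the tethered C10 hydroxyl, because attack by the C8 hydroxyl would give an (E)-cyclooctene lactone, so the C3–C4 bond and the O1–C2 bond of the 10-membered ring form in one operation. The closest known reaction types are the intermolecular photochemical Arndt–Eistert ester synthesis and acylketene (dioxinone) macrolactonisation.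

Step 15
Reactants: 21 (4R,5R,6E,8S,9S,10R)-8-hydroxy-4,5-(isopropylidenedioxy)-2-oxo-10-pentyl-3,4,5,8,9,10-hexahydro-2H-oxecin-9-yl (2E,4R)-2,4-dimethylhex-2-enoate
Product: 22 4,5-O-isopropylidene derivative of the target (trans-6,7-oxirane erythro to the C8 hydroxyl; every stereocentre arranged as in the target)
Conditions: VO(acac)2 (10 mol %), t-BuOOH (1.5 equiv), CH2Cl2, 0 °C → rt
Reagents that add atoms: tert-butyl hydroperoxide, CC(C)(C)OO
Why: Vanadium-catalysed hydroxyl-directed epoxidation (Sharpless–Michaelson). The C8 vanadate can reach only the exposed face of the ring (E)-alkene from the conformer that holds the C8–O bond near the alkene plane, which puts the new C7–O bond erythro to C8–OH (the target oxirane); the C5 oxygen is tied up in the acetonide and the electron-poor enoate does not react.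

Step 16
Reactants: 22 4,5-O-isopropylidene derivative of the target
Product: 23 (4R,5S,6R,7R,8S,9S,10R)-6,7-epoxy-4,5,8-trihydroxy-2-oxo-10-pentyloxecan-9-yl (2E,4R)-2,4-dimethylhex-2-enoate (CNP0548321.2; target)
Conditions: CF3CO2H/H2O (9:1), CH2Cl2, 0 °C
Reagents that add atoms: none
Why: Acid-catalysed acetonide hydrolysis; the oxirane is flanked by two oxygen-bearing carbons and so is deactivated towards acid opening, and both esters survive brief cold acid.

## Compound list

1 | methyl (R)-3-hydroxy-2-methylpropanoate (Roche ester) | COC(=O)[C@H](C)CO | starting material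
2 | methyl (R)-2-methyl-3-(tosyloxy)propanoate | COC(=O)[C@H](C)COS(=O)(=O)c1ccc(C)cc1 | intermediate
3 | methyl (R)-2-methylbutanoate | COC(=O)[C@H](C)CC | intermediate
4 | (R)-2-methylbutanal | O=C[C@H](C)CC | intermediate (not isolated)
5 | ethyl (2E,4R)-2,4-dimethylhex-2-enoate | CCOC(=O)/C(C)=C/[C@H](C)CC | intermediate
6 | (2E,4R)-2,4-dimethylhex-2-enoic acid | OC(=O)/C(C)=C/[C@H](C)CC | intermediate
7 | dimethyl (4S,5S)-2,2-dimethyl-1,3-dioxolane-4,5-dicarboxylate | COC(=O)[C@H]1OC(C)(C)O[C@@H]1C(=O)OC | starting material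
8 | (4S,5S)-2,2-dimethyl-1,3-dioxolane-4,5-dicarboxylic acid | OC(=O)[C@H]1OC(C)(C)O[C@@H]1C(=O)O | intermediate
9 | 1,2-O-isopropylidene-5-O-tosyl-α-D-xylofuranose | CC1(C)O[C@H]2O[C@H](COS(=O)(=O)c3ccc(C)cc3)[C@H](O)[C@H]2O1 | starting material
10 | 5-C-butyl-5-deoxy-1,2-O-isopropylidene-α-D-xylofuranose, (3aR,5R,6S,6aR)-2,2-dimethyl-5-pentyltetrahydrofuro[2,3-d][1,3]dioxol-6-ol | CC1(C)O[C@H]2O[C@H](CCCCC)[C@H](O)[C@H]2O1 | intermediate
11 | 5-C-butyl-5-deoxy-1,2-O-isopropylidene-α-D-erythro-pentofuranos-3-ulose | CC1(C)O[C@H]2O[C@H](CCCCC)C(=O)[C@H]2O1 | intermediate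
12 | 5-C-butyl-5-deoxy-1,2-O-isopropylidene-α-D-ribofuranose, (3aR,5R,6R,6aR)-2,2-dimethyl-5-pentyltetrahydrofuro[2,3-d][1,3]dioxol-6-ol | CC1(C)O[C@H]2O[C@H](CCCCC)[C@@H](O)[C@H]2O1 | intermediate
13 | (2E,4R)-2,4-dimethylhex-2-enoic 2,4,6-trichlorobenzoic anhydride | O=C(OC(=O)/C(C)=C/[C@H](C)CC)c1c(Cl)cc(Cl)cc1Cl | intermediate (not isolated)
14 | 5-C-butyl-5-deoxy-3-O-[(2E,4R)-2,4-dimethylhex-2-enoyl]-1,2-O-isopropylidene-α-D-ribofuranose | CC1(C)O[C@H]2O[C@H](CCCCC)[C@@H](OC(=O)/C(C)=C/[C@H](C)CC)[C@H]2O1 | intermediate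
15 | 5-C-butyl-5-deoxy-3-O-[(2E,4R)-2,4-dimethylhex-2-enoyl]-D-ribofuranose (anomeric mixture) | OC1O[C@H](CCCCC)[C@@H](OC(=O)/C(C)=C/[C@H](C)CC)[C@H]1O | intermediate
16 | (1E,3S,4R,5R)-3,5-dihydroxy-1-iododec-1-en-4-yl (2E,4R)-2,4-dimethylhex-2-enoate | I/C=C/[C@H](O)[C@H](OC(=O)/C(C)=C/[C@H](C)CC)[C@H](O)CCCCC | intermediate
17 | (4S,5R)-5-[(1E,3S,4R,5R)-4-{[(2E,4R)-2,4-dimethylhex-2-enoyl]oxy}-3,5-dihydroxydec-1-en-1-yl]-2,2-dimethyl-1,3-dioxolane-4-carboxylic acid | OC(=O)[C@H]1OC(C)(C)O[C@@H]1/C=C/[C@H](O)[C@H](OC(=O)/C(C)=C/[C@H](C)CC)[C@H](O)CCCCC | intermediate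
18 | isobutyl carbonic mixed anhydride of 17 | CC(C)COC(=O)OC(=O)[C@H]1OC(C)(C)O[C@@H]1/C=C/[C@H](O)[C@H](OC(=O)/C(C)=C/[C@H](C)CC)[C@H](O)CCCCC | intermediate (not isolated)
19 | (1E,3S,4R,5R)-1-[(4R,5S)-5-(diazoacetyl)-2,2-dimethyl-1,3-dioxolan-4-yl]-3,5-dihydroxydec-1-en-4-yl (2E,4R)-2,4-dimethylhex-2-enoate | [N-]=[N+]=CC(=O)[C@H]1OC(C)(C)O[C@@H]1/C=C/[C@H](O)[C@H](OC(=O)/C(C)=C/[C@H](C)CC)[C@H](O)CCCCC | intermediate
20 | ketene from 19 (C4 migrated onto the former diazo carbon, configuration retained) | O=C=C[C@H]1OC(C)(C)O[C@@H]1/C=C/[C@H](O)[C@H](OC(=O)/C(C)=C/[C@H](C)CC)[C@H](O)CCCCC | intermediate (not isolated)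
21 | (4R,5R,6E,8S,9S,10R)-8-hydroxy-4,5-(isopropylidenedioxy)-2-oxo-10-pentyl-3,4,5,8,9,10-hexahydro-2H-oxecin-9-yl (2E,4R)-2,4-dimethylhex-2-enoate | CCCCC[C@H]1OC(=O)C[C@H]2OC(C)(C)O[C@@H]2/C=C/[C@H](O)[C@@H]1OC(=O)/C(C)=C/[C@H](C)CC | intermediate
22 | 4,5-O-isopropylidene derivative of the target (6,7-epoxide in place) | CCCCC[C@H]1OC(=O)C[C@H]2OC(C)(C)O[C@@H]2[C@H]3O[C@@H]3[C@H](O)[C@@H]1OC(=O)/C(C)=C/[C@H](C)CC | intermediate
23 | (4R,5S,6R,7R,8S,9S,10R)-6,7-epoxy-4,5,8-trihydroxy-2-oxo-10-pentyloxecan-9-yl (2E,4R)-2,4-dimethylhex-2-enoate (CNP0548321.2) | CCCCC[C@H]1OC(=O)C[C@@H](O)[C@H](O)[C@H]2O[C@@H]2[C@H](O)[C@@H]1OC(=O)/C(C)=C/[C@H](C)CC | target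

## Step count and risks

Total: 16 steps (4 to acid 6, 1 to diacid 8, 11 from 9 to 23). Longest linear sequence: 12 steps (1 → 23: steps 1–4 to acid 6, then steps 9–16). The chain from 9 (steps 6–16) is 11 steps and the chain from 7 (steps 5, 12–16) is 6 steps.

Steps most likely to fail:

1. Step 12, the photochemical decarboxylative vinylation with the free diacid. Possible failures are double coupling, vicinal bis-decarboxylation, or inhibition of nickel by the dicarboxylate. The fallback sets out from 7 and 16 and comes back at 17. Half-saponification of 7 (KOH, 1.0 equiv, MeOH) gives (4S,5S)-5-(methoxycarbonyl)-2,2-dimethyl-1,3-dioxolane-4-carboxylic acid F1. N-Hydroxyphthalimide and DIC convert it into the N-(acyloxy)phthalimide F2. Nickel-electrocatalysed decarboxylative alkenylation of F2 with 16 (NiCl2·6H2O, 2,2'-bipyridine, silver-nanoparticle-coated cathode from AgNO3, Mg anode, DMF, constant current) gives the trans-configured methyl ester F3. Me3SnOH (ClCH2CH2Cl, 70 °C) cleaves only the methyl ester and returns 17.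

2. Step 14, the proposed new photo-Wolff macrolactonisation. The ketene may dimerise or be hydrated, or the strained ring may close too slowly. The fallback is known chemistry, sets out from 19 and comes back at 21. Irradiating 19 (365 nm) in THF/H2O (9:1) lets water intercept the ketene (classical Arndt–Eistert homologation) to give the homologated seco-acid F4. Yamaguchi activation (2,4,6-Cl3C6H2COCl, Et3N, THF) gives the mixed anhydride F5, which on slow addition to DMAP in PhMe at 80 °C (1 mM) closes the same lactone; the C8 hydroxyl is again excluded by ring strain.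

3. Step 15, the directed epoxidation on the macrocycle. The ring may sit in the conformer that hides the required face or holds the C8–O bond anti to the alkene. The fallback sets out from 17 and comes back at 22 by epoxidising before ring closure. VO(acac)2/t-BuOOH on open-chain 17 gives the epoxy acid F6, using the known erythro preference of acyclic (E)-secondary allylic alcohols; the trans-dioxolane keeps the carboxyl from opening the oxirane. i-BuOCOCl/N-methylmorpholine gives the mixed anhydride F7, and CH2N2 then gives the epoxy diazoketone F8. Irradiation as in step 14 gives the ketene F9, which closes onto the C10 hydroxyl to give 22; the 8-membered alternative would contain a trans-fused oxirane.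

## Further compounds

F1 | step 12 | (4S,5S)-5-(methoxycarbonyl)-2,2-dimethyl-1,3-dioxolane-4-carboxylic acid | COC(=O)[C@H]1OC(C)(C)O[C@@H]1C(=O)O
F2 | step 12 | 1,3-dioxoisoindolin-2-yl methyl (4S,5S)-2,2-dimethyl-1,3-dioxolane-4,5-dicarboxylate | COC(=O)[C@H]1OC(C)(C)O[C@@H]1C(=O)ON1C(=O)c2ccccc2C1=O
F3 | step 12 | methyl ester of 17 | COC(=O)[C@H]1OC(C)(C)O[C@@H]1/C=C/[C@H](O)[C@H](OC(=O)/C(C)=C/[C@H](C)CC)[C@H](O)CCCCC
F4 | step 14 | 2-{(4R,5R)-5-[(1E,3S,4R,5R)-4-{[(2E,4R)-2,4-dimethylhex-2-enoyl]oxy}-3,5-dihydroxydec-1-en-1-yl]-2,2-dimethyl-1,3-dioxolan-4-yl}acetic acid (seco-acid) | OC(=O)C[C@H]1OC(C)(C)O[C@@H]1/C=C/[C@H](O)[C@H](OC(=O)/C(C)=C/[C@H](C)CC)[C@H](O)CCCCC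
F5 | step 14 | mixed anhydride of F4 with 2,4,6-trichlorobenzoic acid | O=C(OC(=O)C[C@H]1OC(C)(C)O[C@@H]1/C=C/[C@H](O)[C@H](OC(=O)/C(C)=C/[C@H](C)CC)[C@H](O)CCCCC)c1c(Cl)cc(Cl)cc1Cl
F6 | step 15 | 6,7-epoxide of acid 17 (oxirane configured as in the target) | OC(=O)[C@H]1OC(C)(C)O[C@@H]1[C@H]2O[C@@H]2[C@H](O)[C@H](OC(=O)/C(C)=C/[C@H](C)CC)[C@H](O)CCCCC
F7 | step 15 | isobutyl carbonic mixed anhydride of F6 | CC(C)COC(=O)OC(=O)[C@H]1OC(C)(C)O[C@@H]1[C@H]2O[C@@H]2[C@H](O)[C@H](OC(=O)/C(C)=C/[C@H](C)CC)[C@H](O)CCCCC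
F8 | step 15 | epoxy diazoketone (6,7-epoxide of 19) | [N-]=[N+]=CC(=O)[C@H]1OC(C)(C)O[C@@H]1[C@H]2O[C@@H]2[C@H](O)[C@H](OC(=O)/C(C)=C/[C@H](C)CC)[C@H](O)CCCCC
F9 | step 15 | epoxy ketene (6,7-epoxide of 20) | O=C=C[C@H]1OC(C)(C)O[C@@H]1[C@H]2O[C@@H]2[C@H](O)[C@H](OC(=O)/C(C)=C/[C@H](C)CC)[C@H](O)CCCCC
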